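**Retrosynthetic overview** (locants are those of the benzo[7]annulene skeleton of the target)

- The two (Z)-2-methylbut-2-enoyl groups go on last; the seven-membered ring is opened at C8=C9 (ring-closing metathesis of a vinyl and an isopropenyl group on a cyclohexenone).
- The C6/C7 syn-diol with its vinyl group comes from an aldehyde at C-6 and a (Z)-γ-alkoxyallylborane; the aldehyde comes from a nitromethyl group (Nef reaction).
- The six-membered ring is opened at the enone bond C3=C4 (aldol condensation) and at C4a–C5 (Michael addition), giving an acyclic δ-keto aldehyde and 2-methyl-1-nitropropene.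
- Enabling feature: C-4a, the ring-fusion CH γ to the C-2 carbonyl, carries the quaternary C-5 (CMe2), whose neighbour C-6 bears oxygen. Once C3=C4 is opened, C-4a is the α-carbon of an aldehyde (enamine nucleophile), C-5 the β,β-dimethyl carbon of a nitroalkene and C-6 its nitromethyl carbon.
- The keto aldehyde comes from a rhodium-catalysed isopropenyl addition (sets C-9a) to an enone made by cross-metathesis. Ring order: six-membered ring first (step 4), seven-membered ring second (step 7).

Key step: step 4

Assumption: 2-methyl-1-nitroprop-1-ene and 3-(methoxymethoxy)prop-1-ene are taken as purchasable, and (−)-Ipc2BOMe means the borinate made from (+)-α-pinene.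

**Route**

Step 1
Reactants: 1 but-3-en-1-ol, 2 pent-1-en-3-one
Product: 3 (4E)-7-hydroxyhept-4-en-3-one
Conditions: second-generation Hoveyda–Grubbs catalyst (3 mol%), 2 (3 equiv), CH2Cl2, 40 °C
Reagents that add atoms: none
Why: Olefin cross-metathesis of a terminal alkene with an electron-poor vinyl ketone is selective for the cross product and should give the E-enone.

Step 2
Reactants: 3 (4E)-7-hydroxyhept-4-en-3-one, 4 4,4,5,5-tetramethyl-2-(prop-1-en-2-yl)-1,3,2-dioxaborolane
Product: 5 (5S)-7-hydroxy-5-(prop-1-en-2-yl)heptan-3-one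
Conditions: [Rh(cod)Cl]2 (1.5 mol%), (R)-BINAP (3.3 mol%), KOH (0.2 equiv), 1,4-dioxane/H2O (10:1), 60 °C
Reagents that add atoms: none
Why: Hayashi–Miyaura asymmetric conjugate addition, in which the alkenylrhodium–(R)-BINAP species adds to one face of the E-enone and should set C-5 as S, the free hydroxyl being tolerated.

Step 3
Reactants: 5 (5S)-7-hydroxy-5-(prop-1-en-2-yl)heptan-3-one
Product: 6 (3S)-5-oxo-3-(prop-1-en-2-yl)heptanal
Conditions: Dess–Martin periodinane, CH2Cl2, 0 °C to rt; crude product used at once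
Reagents that add atoms: none
Why: Dess–Martin oxidation of the primary alcohol leaves the ketone and the stereocentre untouched and gives the δ-keto aldehyde, which is not stored because it can close to a cyclohexenone on standing.

Step 4
Reactants: 6 (3S)-5-oxo-3-(prop-1-en-2-yl)heptanal, 7 2-methyl-1-nitroprop-1-ene
Product: 9 (4S,5R)-2-methyl-4-(2-methyl-1-nitropropan-2-yl)-5-(prop-1-en-2-yl)cyclohex-2-en-1-one, via nitro keto aldehyde 8 (not isolated)
Conditions: (R)-2-[diphenyl(trimethylsilyloxy)methyl]pyrrolidine (20 mol%), 4-nitrophenol (20 mol%), 7 (2 equiv), toluene, 0 °C to rt; then Bn2NH·CF3CO2H (30 mol%), 50 °C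
Reagents that add atoms: none
Why: The secondary amine condenses only with the aldehyde of 6 to an E-enamine whose C-2 attacks the dimethyl-substituted carbon of 7 (Michael addition), and hydrolysis releases 8. The ammonium salt then promotes an intramolecular aldol condensation in which the CH2 of the ethyl ketone (C-6 of 8) attacks the aldehyde carbon C-1 and water is lost, so the new C(Me)=CH bond of the enone is the ring-closing bond (6-enolexo-exo-trig). The closest known reaction types are the amine-catalysed Michael addition of aldehydes to β,β-disubstituted nitroalkenes and the aldol condensation of 5-oxo aldehydes to 4-substituted cyclohex-2-enones (Robinson-type annulation). The new stereocentre (C-2 of 8, C-4 of 9) is set by the catalyst, whose diphenyl(silyloxy)methyl group shields one enamine face, so the R catalyst should give 2S; the two substituents at the existing C-3 are of similar size and leave the choice to the catalyst. The step needs chemoselectivity (the bulky amine does not activate the ketone, so conjugate addition precedes ring closure), regioselectivity in the aldol step (only the ethyl CH2 can give a six-membered ring, the other α-carbon would give a four-membered ring) and retention at C-2, which the quaternary neighbour secures by hindering renewed enamine formation. The resulting 4S,5R product has the nitro-tert-butyl and isopropenyl groups cis, as the seven-membered ring requires.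

Step 5
Reactants: 9 (4S,5R)-2-methyl-4-(2-methyl-1-nitropropan-2-yl)-5-(prop-1-en-2-yl)cyclohex-2-en-1-one
Product: 11 2-methyl-2-[(1S,6R)-3-methyl-4-oxo-6-(prop-1-en-2-yl)cyclohex-2-en-1-yl]propanal, via sodium nitronate 10 (not isolated)
Conditions: NaOMe, MeOH, 0 °C; then aq. TiCl3, NH4OAc buffer (pH 5), THF, 0 °C to rt; product used at once
Reagents that add atoms: water, O
Why: Nef reaction in its reductive form, in which the nitronate is reduced by trivalent titanium to the imine and hydrolysed at buffered pH to an aldehyde that has no α-hydrogen, while the enone is spared and the cold, buffered medium should prevent a carbonyl-ene closure onto the neighbouring isopropenyl group.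

Step 6
Reactants: 11 2-methyl-2-[(1S,6R)-3-methyl-4-oxo-6-(prop-1-en-2-yl)cyclohex-2-en-1-yl]propanal, 12 3-(methoxymethoxy)prop-1-ene
Product: 15 (4S,5R)-4-[(3R,4R)-3-hydroxy-4-(methoxymethoxy)-2-methylhex-5-en-2-yl]-2-methyl-5-(prop-1-en-2-yl)cyclohex-2-en-1-one, via (Z)-3-(methoxymethoxy)allyllithium 13 (not isolated), via (Z)-3-(methoxymethoxy)allyl(diisopinocampheyl)borane 14 (not isolated)
Conditions: 12, s-BuLi, THF, −78 °C; (−)-Ipc2BOMe; BF3·OEt2; then 11, −78 °C; HOCH2CH2NH2 work-up
Reagents that add atoms: none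
Why: Brown asymmetric (Z)-γ-alkoxyallylboration, in which the Z-allylborane reacts through a chair transition state to give the syn diol monoether and the isopinocampheyl groups direct attack to the Si face of the aldehyde, so 3R and 4R should be set by reagent control while the conjugated ketone does not react at −78 °C.

Step 7
Reactants: 15 (4S,5R)-4-[(3R,4R)-3-hydroxy-4-(methoxymethoxy)-2-methylhex-5-en-2-yl]-2-methyl-5-(prop-1-en-2-yl)cyclohex-2-en-1-one
Product: 16 (4aS,6R,7R,9aR)-6-hydroxy-7-(methoxymethoxy)-3,5,5,9-tetramethyl-1,4a,5,6,7,9a-hexahydro-2H-benzo[7]annulen-2-one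
Conditions: second-generation Grubbs catalyst (10 mol%), toluene (0.002 M), 80 °C
Reagents that add atoms: none
Why: Ring-closing metathesis of the vinyl group with the 1,1-disubstituted isopropenyl group closes the seven-membered ring as the trisubstituted cycloalkene, the cis arrangement at C-4/C-5 bringing the olefins together while the electron-poor enone olefin stays inert and no stereocentre is touched.

Step 8
Reactants: 16 (4aS,6R,7R,9aR)-6-hydroxy-7-(methoxymethoxy)-3,5,5,9-tetramethyl-1,4a,5,6,7,9a-hexahydro-2H-benzo[7]annulen-2-one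
Product: 17 (4aS,6R,7R,9aR)-6,7-dihydroxy-3,5,5,9-tetramethyl-1,4a,5,6,7,9a-hexahydro-2H-benzo[7]annulen-2-one
Conditions: aq. HCl (0.5 M), MeOH, rt to 40 °C
Reagents that add atoms: none
Why: Acid-catalysed acetal exchange cleaves the methoxymethyl ether at its O–CH2–O carbon, so the C–O bonds at C-6 and C-7 are not broken.

Step 9
Reactants: 17 (4aS,6R,7R,9aR)-6,7-dihydroxy-3,5,5,9-tetramethyl-1,4a,5,6,7,9a-hexahydro-2H-benzo[7]annulen-2-one, 18 (2Z)-2-methylbut-2-enoic acid
Product: 20 (4aS,6R,7R,9aR)-3,5,5,9-tetramethyl-2-oxo-2,4a,5,6,7,9a-hexahydro-1H-benzo[7]annulene-6,7-diyl bis[(2Z)-2-methylbut-2-enoate], via mixed 2,4,6-trichlorobenzoic anhydride 19 (not isolated)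
Conditions: 18 (5 equiv), 2,4,6-trichlorobenzoyl chloride (5 equiv), Et3N, toluene, rt; then 17, toluene, 80 °C (no DMAP)
Reagents that add atoms: none
Why: Yamaguchi esterification through the mixed anhydride acylates both secondary hydroxyls at the acyl–oxygen bond without touching the stereocentres, and leaving out a nucleophilic pyridine catalyst should keep the Z geometry of the acyl groups.

**Compound list**

1 | but-3-en-1-ol | C=CCCO | starting material
2 | pent-1-en-3-one | CCC(=O)C=C | starting material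
3 | (4E)-7-hydroxyhept-4-en-3-one | CCC(=O)/C=C/CCO | intermediate
4 | 4,4,5,5-tetramethyl-2-(prop-1-en-2-yl)-1,3,2-dioxaborolane | CC(=C)B1OC(C)(C)C(C)(C)O1 | starting material
5 | (5S)-7-hydroxy-5-(prop-1-en-2-yl)heptan-3-one | CCC(=O)C[C@@H](C(C)=C)CCO | intermediate
6 | (3S)-5-oxo-3-(prop-1-en-2-yl)heptanal | CCC(=O)C[C@@H](C(C)=C)CC=O | intermediate
7 | 2-methyl-1-nitroprop-1-ene | CC(C)=C[N+](=O)[O-] | starting material
8 | (2S,3R)-2-(2-methyl-1-nitropropan-2-yl)-5-oxo-3-(prop-1-en-2-yl)heptanal | CCC(=O)C[C@@H](C(C)=C)[C@H](C=O)C(C)(C)C[N+](=O)[O-] | intermediate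
9 | (4S,5R)-2-methyl-4-(2-methyl-1-nitropropan-2-yl)-5-(prop-1-en-2-yl)cyclohex-2-en-1-one | [O-][N+](=O)CC(C)(C)[C@H]1C=C(C)C(=O)C[C@H]1C(C)=C | intermediate
10 | sodium nitronate of 9 | [Na+].[O-][N+]([O-])=CC(C)(C)[C@H]1C=C(C)C(=O)C[C@H]1C(C)=C | intermediate
11 | 2-methyl-2-[(1S,6R)-3-methyl-4-oxo-6-(prop-1-en-2-yl)cyclohex-2-en-1-yl]propanal | O=CC(C)(C)[C@H]1C=C(C)C(=O)C[C@H]1C(C)=C | intermediate
12 | 3-(methoxymethoxy)prop-1-ene | C=CCOCOC | starting material
13 | [(2Z)-3-(methoxymethoxy)prop-2-en-1-yl]lithium | COCO/C=C\C[Li] | intermediate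
14 | [(2Z)-3-(methoxymethoxy)prop-2-en-1-yl]bis[(1R,2S,3R,5R)-2,6,6-trimethylbicyclo[3.1.1]heptan-3-yl]borane | COCO/C=C\CB([C@@H]1C[C@@H]2C[C@H]([C@H]1C)C2(C)C)[C@@H]1C[C@@H]2C[C@H]([C@H]1C)C2(C)C | intermediate
15 | (4S,5R)-4-[(3R,4R)-3-hydroxy-4-(methoxymethoxy)-2-methylhex-5-en-2-yl]-2-methyl-5-(prop-1-en-2-yl)cyclohex-2-en-1-one | COCO[C@H](C=C)[C@H](O)C(C)(C)[C@H]1C=C(C)C(=O)C[C@H]1C(C)=C | intermediate
16 | (4aS,6R,7R,9aR)-6-hydroxy-7-(methoxymethoxy)-3,5,5,9-tetramethyl-1,4a,5,6,7,9a-hexahydro-2H-benzo[7]annulen-2-one | COCO[C@@H]1C=C(C)[C@@H]2CC(=O)C(C)=C[C@@H]2C(C)(C)[C@H]1O | intermediate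
17 | (4aS,6R,7R,9aR)-6,7-dihydroxy-3,5,5,9-tetramethyl-1,4a,5,6,7,9a-hexahydro-2H-benzo[7]annulen-2-one | O[C@@H]1C=C(C)[C@@H]2CC(=O)C(C)=C[C@@H]2C(C)(C)[C@H]1O | intermediate
18 | (2Z)-2-methylbut-2-enoic acid (angelic acid) | C/C=C(/C)C(=O)O | starting material
19 | (2Z)-2-methylbut-2-enoic 2,4,6-trichlorobenzoic anhydride | C/C=C(/C)C(=O)OC(=O)c1c(Cl)cc(Cl)cc1Cl | intermediate
20 | (4aS,6R,7R,9aR)-3,5,5,9-tetramethyl-2-oxo-2,4a,5,6,7,9a-hexahydro-1H-benzo[7]annulene-6,7-diyl bis[(2Z)-2-methylbut-2-enoate] | C/C=C(/C)C(=O)O[C@@H]1C=C(C)[C@@H]2CC(=O)C(C)=C[C@@H]2C(C)(C)[C@H]1OC(=O)/C(C)=C\C | target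

**Step count and risks**

Total step count: 9. Longest linear sequence: 9 steps (1 and 2 to 20).

Steps most likely to fail:

Step 4. The conjugate addition has to form a quaternary carbon next to a branched α-carbon, and it may be slow. During a slow reaction 6 can close on its own to the unsubstituted cyclohexenone, the nitroalkene can slip into its allylic isomer, and the configuration at C-2 of 8 can erode before ring closure. The fallback sets out from 5 and returns at 8; it takes the ketone out of play and uses a stronger, auxiliary-controlled nucleophile. The ketone of 5 is masked with ethylene glycol and TsOH to give (3S)-3-[(2-ethyl-1,3-dioxolan-2-yl)methyl]-4-methylpent-4-en-1-ol F1. Dess–Martin oxidation gives (3S)-3-[(2-ethyl-1,3-dioxolan-2-yl)methyl]-4-methylpent-4-enal F2. Condensation with (2S)-2-(methoxymethyl)pyrrolidin-1-amine gives the hydrazone (2S)-N-{(1E,3S)-3-[(2-ethyl-1,3-dioxolan-2-yl)methyl]-4-methylpent-4-en-1-ylidene}-2-(methoxymethyl)pyrrolidin-1-amine F3. Deprotonation with LiN(iPr)2 in THF at −78 °C and Michael addition of the aza-enolate to 7 should give (2S)-N-{(1E,2S,3R)-3-[(2-ethyl-1,3-dioxolan-2-yl)methyl]-4-methyl-2-(2-methyl-1-nitropropan-2-yl)pent-4-en-1-ylidene}-2-(methoxymethyl)pyrrolidin-1-amine F4. Aqueous oxalic acid followed by dilute HCl in THF removes the auxiliary and the dioxolane to give 8, which is cyclised with Bn2NH·CF3CO2H as in step 4.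

Step 5. The reduction may stop at the oxime, the low-valent titanium may attack the enone, and acid contact may trigger a carbonyl-ene closure of the freed aldehyde onto the cis isopropenyl group. The fallback sets out from 9 and returns at 11; it is metal-free and passes through an isolable oxime. Treatment of 9 with BnBr, KOH and n-Bu4NI in THF (O-benzylation of the nitronate and loss of benzaldehyde) should give 2-methyl-2-[(1S,6R)-3-methyl-4-oxo-6-(prop-1-en-2-yl)cyclohex-2-en-1-yl]propanal oxime F5. The oxime is then exchanged onto glyoxylic acid in water/THF at rt to release 11.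

Step 9. Acylation of the hindered hydroxyl at C-6, which sits next to the quaternary carbon, may stay incomplete, and forcing conditions may isomerise the Z acyl groups to the E isomers. The fallback sets out from 17 and returns at 20; it builds the double bonds on the ester after acylation. Compound 17 is acylated with 2-[bis(2,2,2-trifluoroethoxy)phosphoryl]propanoic acid (DCC, DMAP, CH2Cl2), where no olefin geometry is at stake, to give (4aS,6R,7R,9aR)-3,5,5,9-tetramethyl-2-oxo-2,4a,5,6,7,9a-hexahydro-1H-benzo[7]annulene-6,7-diyl bis{2-[bis(2,2,2-trifluoroethoxy)phosphoryl]propanoate} F6. A Z-selective Horner–Wadsworth–Emmons reaction of the Still–Gennari type (KN(SiMe3)2, 18-crown-6, acetaldehyde, THF, −78 °C) then forms both Z double bonds; the phosphonate α-hydrogens are far more acidic than those of the ring ketone.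

Further compounds
F1 | step 4 | (3S)-3-[(2-ethyl-1,3-dioxolan-2-yl)methyl]-4-methylpent-4-en-1-ol | CCC1(OCCO1)C[C@@H](C(C)=C)CCO
F2 | step 4 | (3S)-3-[(2-ethyl-1,3-dioxolan-2-yl)methyl]-4-methylpent-4-enal | CCC1(OCCO1)C[C@@H](C(C)=C)CC=O
F3 | step 4 | (2S)-N-{(1E,3S)-3-[(2-ethyl-1,3-dioxolan-2-yl)methyl]-4-methylpent-4-en-1-ylidene}-2-(methoxymethyl)pyrrolidin-1-amine | CCC1(OCCO1)C[C@@H](C(C)=C)C/C=N/N1CCC[C@H]1COC
F4 | step 4 | (2S)-N-{(1E,2S,3R)-3-[(2-ethyl-1,3-dioxolan-2-yl)methyl]-4-methyl-2-(2-methyl-1-nitropropan-2-yl)pent-4-en-1-ylidene}-2-(methoxymethyl)pyrrolidin-1-amine | CCC1(OCCO1)C[C@@H](C(C)=C)[C@H](/C=N/N1CCC[C@H]1COC)C(C)(C)C[N+](=O)[O-]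
F5 | step 5 | 2-methyl-2-[(1S,6R)-3-methyl-4-oxo-6-(prop-1-en-2-yl)cyclohex-2-en-1-yl]propanal oxime | ON=CC(C)(C)[C@H]1C=C(C)C(=O)C[C@H]1C(C)=C
F6 | step 9 | (4aS,6R,7R,9aR)-3,5,5,9-tetramethyl-2-oxo-2,4a,5,6,7,9a-hexahydro-1H-benzo[7]annulene-6,7-diyl bis{2-[bis(2,2,2-trifluoroethoxy)phosphoryl]propanoate} | CC(C(=O)O[C@@H]1C=C(C)[C@@H]2CC(=O)C(C)=C[C@@H]2C(C)(C)[C@H]1OC(=O)C(C)P(=O)(OCC(F)(F)F)OCC(F)(F)F)P(=O)(OCC(F)(F)F)OCC(F)(F)F
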